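## The problem

Numbering used throughout: ring C1(=O)–C2(CH2OAc)=C3H–C4(=O)–C5–C6H with the oxirane across C5–C6; chain on C5: C7H(OAc)–C8H=C9(CH3)–C10H=C11H–C12H=O.

Target 26 is a single carbocycle, a cyclohex-2-ene-1,4-dione, cis-fused to an oxirane. C2 carries an acetoxymethyl group, and the fully substituted oxirane carbon C5 carries a six-carbon chain that starts at the acetoxy carbinol C7 and ends as an (8E,10E)-dienal. There are three contiguous stereocentres, C5 (R), C6 (S) and C7 (S). C6 is tied to C5 by the three-membered ring, so the real task is the relation between the quaternary C5 and the exocyclic C7. C7 is the only centre that can be bought from the chiral pool, and because it sits next to C5 it can direct the face of a C5 carbonyl. The epoxy-enedione (opened, reduced or aromatised by bases, nucleophiles and reductants), the 2-(acetoxymethyl)enone (an allylic acetate open to SN2′ attack), the C7 acetate and the dienal will not survive rough treatment. Both acetates and the C4 carbonyl must therefore come last, under neutral or weakly acidic conditions. The enabling feature is that the oxirane lies α,β to the C1 ketone with C5 fully substituted, a glycidic ketone, and that C5–C6 is also a ring bond. A C6 α-chloro enolate adding to a C5 ketone can thus close the carbocycle and the oxirane together. This requires a Z C2=C3 bond in the open precursor and C4 below the ketone level. As a carbinol, C4 then carries the most acidic hydrogen of the precursor, and that is the price of the plan.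

## Retrosynthesis

**Acetates and C4 carbonyl (26 ⇒ 25 ⇒ 24 ⇒ 23 ⇒ 22).** The C4=O bond and the two acetyl–oxygen bonds are cut first. Carrying the enedione or either acetate further back would expose them to organolithium, aluminium amide and fluoride reagents. The precursors differ from 26 only in oxidation level and acylation: 25 is the C4 alcohol, 24 the diol, 23 the bis-silyl ether and 22 the C7 alcohol. The forward steps must acetylate the primary alcohol of 24 beside the hindered C4 alcohol and oxidise C4 without base.

**Dienal chain (22 ⇒ 20 ⇒ 17 ⇒ 16).** C10=C11 and C8=C9 are cut as two Wittig olefinations with the commercial formyl ylides 21 and 18, back to diol 17 and its acetonide 16. Carrying the diene through the ring closure was rejected because C7–H would then be both α to the C5 ketone and allylic. A single four-carbon olefination would need a reagent that cannot be bought. The cut removes five carbons and two alkenes and leaves C8 as the oxygen that came with the chiral-pool C7. The forward steps must oxidise only the primary hydroxyl of 17 and give E alkenes.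

**Key disconnection (16 ⇒ 14).** C5–C6 and O–C6 are cut together, as an intramolecular Darzens condensation of the chloromethyl diketone 14. A cut at C2=C3 would leave the oxirane and its quaternary carbon to be built stereoselectively on an open chain. The chosen cut removes both rings and two stereocentres at once, and 14 is acyclic with only C4 and C7 stereogenic. The forward reaction must enolise C6 and not C4 or C7, choose one face of the C5 ketone, and find C6 close to C5.

**C5 ketone and chloromethyl ketone (14 ⇒ 13 ⇒ 12 ⇒ 9 + 10).** The C5 carbonyl is traced to alcohol 13 and its triethylsilyl ether 12. The C1–C6 bond is cut to Weinreb amide 9 and the chloromethyl carbenoid from 10. The C5 ketone cannot be present when the carbenoid is used, hence the temporary silyl ether on O5. Chlorination of a methyl ketone is the longer alternative and is kept as a fallback. The forward step needs clean 1,2-addition to a Z, α-branched enamide.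

**Opening the lactone (9 ⇒ 8 ⇒ 7 ⇒ 6).** The amide C1–N bond and the O4–Si bond lead back to butenolide 7 and the aldol adduct 6. The lactone ring is what guarantees the Z C2=C3 geometry, and it keeps O4 masked while O5 is silylated. Adding the carbenoid directly to the lactone was rejected because the cyclic hemiketal it would leave can dehydrate with aromatisation. The forward step must open the lactone without conjugate addition and trap O4 before it closes again.

**C4–C5 bond (6 ⇒ 4 + 5).** A vinylogous Mukaiyama aldol disconnection gives silyloxyfuran 4 and (S)-glyceraldehyde acetonide 5. One bond joins the C1–C4 unit to C5, C7 and C8 and delivers O4 and O5 already differentiated. Only C7 has to survive: C5 is oxidised and C4 is sacrificial, so the diastereoselectivity of the aldol step matters only through the match of C4 with C7 in the ring closure.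

**Hydroxymethyl group (4 ⇒ 3 ⇒ 1 + 2).** The C2–CH2 bond is cut as a Morita–Baylis–Hillman reaction of furan-2(5H)-one 1 with formaldehyde 2. Late hydroxymethylation of the cyclohexenone was rejected because it would place a nucleophile-catalysed step on the base-sensitive epoxy enone. It would also create the reactive acetoxymethyl enone before the Wittig steps.

## Roads not taken

**Alternative 1:** The ring and C7 are taken from an arene, benzoic acid A1, and the cut is the pair of C–O bonds at C5 and C6. In the forward key step benzoate 1,2-dioxygenase in whole cells adds dioxygen cis across the ipso and ortho carbons to give the diene diol acid A2, whose carboxyl carbon is C7.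
- Merits: one step from a commodity arene sets the quaternary C5 and C6 as a single enantiomer. By atom mapping, both C–O bonds of A2 already have the sense that 26 needs.
- Weak points: A2 has two hydroxyls where 26 has one bridging oxygen, so the C6 oxygen must be activated, displaced and re-closed with double inversion. The C1 and C4 oxygens and the C2 carbon must be added to a diene that rearomatises easily by dehydration. C7 arrives as a carboxyl, so its configuration would have to be made by addition next to the quaternary C5 with uncertain induction. Fermentation capacity is needed.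
- Comparison: in the certainty with which C5 and C6 are set, this road is better than the chosen one, whose key step is unproven. The chosen plan sets against it that C7 is bought and then steers C5, that C1, the C2 substituent and the C4 oxygen are in place when the ring closes, and that no labile diene has to be reshaped by redox steps.

**Alternative 2:** The cut is the C2=C3 bond. In the forward key step a ruthenium alkylidene (second-generation Grubbs catalyst) joins the C3 vinyl group and the 1,1-disubstituted C2 alkene of diene A3 with loss of ethylene, giving the epoxycyclohexenediol A4.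
- Merits: ring-closing metathesis is neutral and well understood and tolerates acetates and an oxirane. A4 already holds both acetates and the whole chain, so only two alcohol oxidations and an acetal hydrolysis remain.
- Weak points: every stereocentre of A3, including the trisubstituted oxirane with its quaternary carbon and two sacrificial carbinols, must be assembled on an open chain. The hardest problem is moved, not solved. The C8=C9 alkene of the chain can engage the alkylidene and close a five-membered ring through C3, C4, C5, C7 and C8 with loss of the chain end. The 1,1-disubstituted alkene is a slow partner.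
- Comparison: the ring closure itself is more reliable than the chosen key step and the endgame is shorter. The chosen plan sets against this that the oxirane and its two stereocentres need no separate stereocontrolled construction, and that no chain alkene is present when the ring is closed.

**Alternative 3:** The cuts are C4–C5, C6–C1 and C3–C4. The arene is assembled from the pentacarbonyl chromium carbene complex A5 (zerovalent chromium; C1 to C3 and the CH2O carbon), the propargylic alkyne A6 (C5, C6, C7 and the chain) and one carbonyl ligand (C4). The forward key step is a Dötz benzannulation to the 4-methoxyphenol A7.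
- Merits: highly convergent, with three bonds and the ring formed in one step. The regiochemistry is fixed by the terminal alkyne, and C7 comes from a propargylic alcohol of known configuration.
- Weak points: A7 is flat. After oxidative dearomatisation a mono-epoxidation would have to choose between two trisubstituted ring double bonds and between two faces, with only the exocyclic C7 to guide it. Stoichiometric chromium is needed. The oxidative demethylation threatens the dienyl acetal and the benzylic, allylic C7 ether.
- Comparison: this road reaches the full carbon skeleton in fewer steps and with better convergence than the chosen plan. It postpones the stereochemical problem to the most sensitive intermediate, whereas the chosen plan solves it in the ring-forming step under control of C7.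

Key step: step 10

Assumption: the Morita–Baylis–Hillman hydroxymethylation, established for cyclic enones with formalin and for butenolides with aliphatic aldehydes, is taken to extend to furan-2(5H)-one with formaldehyde.

## Route

Step 1
Reactants: 1 furan-2(5H)-one; 2 formaldehyde
Product: 3 3-(hydroxymethyl)furan-2(5H)-one
Conditions: aq. HCHO (37 %), n-Bu3P (0.2 equiv), THF, 0 °C → rt
Reagents that add atoms: none
Why: Morita–Baylis–Hillman reaction: the phosphine adds to the β-carbon of the butenolide, the enolate adds to formaldehyde at the α-carbon and loss of the phosphine restores the ring alkene; formaldehyde, the most reactive acceptor, should offset the modest reactivity of the lactone.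

Step 2
Reactants: 3 3-(hydroxymethyl)furan-2(5H)-one
Product: 4 2-(triisopropylsilyloxy)-3-[(triisopropylsilyloxy)methyl]furan
Conditions: i-Pr3SiOTf (2.2 equiv), Et3N (3 equiv), CH2Cl2, 0 °C
Reagents that add atoms: triisopropylsilyl trifluoromethanesulfonate, CC(C)[Si](C(C)C)(C(C)C)OS(=O)(=O)C(F)(F)F
Why: Silyl triflate/amine silylation of the alcohol and O-silylation of the butenolide dienolate to the aromatic 2-silyloxyfuran; one bulky silyl group serves both oxygens, and the primary triisopropylsilyl ether should outlast every later acidic step.

Step 3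
Reactants: 4 bis-silyl furan; 5 (S)-glyceraldehyde acetonide
Product: 6 butenolide aldol adduct (4S,5R,7S) with free C5 hydroxyl
Conditions: BF3·OEt2 (1.1 equiv), CH2Cl2, −78 °C; aq. NaHCO3
Reagents that add atoms: none
Why: Vinylogous Mukaiyama aldol reaction: the silyloxyfuran attacks the activated aldehyde through its free α-carbon (the future C4) and forms the C4–C5 bond; by analogy with the parent silyloxyfuran the 4,5-syn-5,7-anti adduct (Felkin addition) should dominate. C5 is oxidised and C4 removed later, so only C7, which is not touched, has to survive.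

Step 4
Reactants: 6 butenolide aldol adduct
Product: 7 C5 triethylsilyl ether of 6
Conditions: Et3SiCl, imidazole, CH2Cl2, 0 °C → rt
Reagents that add atoms: chlorotriethylsilane, CC[Si](Cl)(CC)CC
Why: Standard silyl chloride/imidazole silylation; triethylsilyl is a temporary mask for O5 that can later be removed beside the tert-butyldimethylsilyl and triisopropylsilyl ethers.

Step 5
Reactants: 7 silylated butenolide
Product: 8 (Z)-4-hydroxy Weinreb amide
Conditions: MeNH(OMe)·HCl, AlMe3, CH2Cl2, 0 °C → rt; aq. potassium sodium tartrate
Reagents that add atoms: N,O-dimethylhydroxylamine hydrochloride, CNOC.Cl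
Why: Weinreb aminolysis of a lactone with the aluminium amide formed from AlMe3 and the amine salt; acyl substitution frees O4 and keeps the Z geometry imposed by the ring. The crude hydroxy amide is used at once because it can relactonise.

Step 6
Reactants: 8 (Z)-4-hydroxy Weinreb amide
Product: 9 (Z)-4-(tert-butyldimethylsilyloxy) Weinreb amide
Conditions: t-BuMe2SiOTf, 2,6-lutidine, CH2Cl2, −78 °C
Reagents that add atoms: tert-butyldimethylsilyl trifluoromethanesulfonate, CC(C)(C)[Si](C)(C)OS(=O)(=O)C(F)(F)F
Why: Silyl triflate/lutidine silylation at low temperature traps O4 before relactonisation; the bulky silyl ether also shields the C4 hydrogen for the key step.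

Step 7
Reactants: 9 silylated Weinreb amide; 10 chloroiodomethane
Product: 12 (Z)-chloromethyl enone with C5 triethylsilyl ether, via lithium hemiaminal alkoxide 11 (not isolated)
Conditions: MeLi·LiBr, THF/Et2O, −78 °C (carbenoid generated in the presence of 9); aq. NH4Cl
Reagents that add atoms: none
Why: Weinreb ketone synthesis with a lithium carbenoid: chloromethyllithium from iodine–lithium exchange adds to the amide carbonyl, and the chelated adduct 11 holds until work-up, so over-addition and conjugate addition should not interfere.

Step 8
Reactants: 12 (Z)-chloromethyl enone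
Product: 13 C5 alcohol of 12
Conditions: Et3N·3HF, MeCN/THF, 0 °C
Reagents that add atoms: none
Why: Selective fluoride-mediated desilylation: the triethylsilyl ether should cleave much faster than the hindered secondary tert-butyldimethylsilyl and the primary triisopropylsilyl ethers. The buffered reagent avoids free base (silyl migration, enolisation) and free pyridine (alkylation by the chloromethyl ketone).

Step 9
Reactants: 13 C5 alcohol
Product: 14 (Z)-chloromethyl ene-diketone (4S,7S), the ring-closure precursor
Conditions: Dess–Martin periodinane, NaHCO3, CH2Cl2, 0 °C → rt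
Reagents that add atoms: none
Why: Dess–Martin oxidation under buffered, non-basic conditions; any cyclic hemiketal form of 13 is drained through the open hydroxy ketone. The diketone is used without storage.

Step 10
Reactants: 14 (Z)-chloromethyl ene-diketone
Product: 16 epoxy enone (4S,5R,6S,7S) carrying the C4 silyl ether and the C7/C8 acetonide, via lithium chloro aldolate 15 (not isolated)
Conditions: LiN(SiMe3)2 (1.05 equiv), PhMe/THF (10:1), −78 → 0 °C, 0.01 M, 14 added to the base; pH 7 buffer
Reagents that add atoms: none
Why: Proposed new method: kinetic deprotonation of the chlorine-acidified primary C6 methylene gives the lithium enolate of 14, which adds to the C5 ketone in a 6-(enolexo)-exo-trig aldol closure of the carbocycle, and the tertiary alkoxide of 15 then displaces chloride in a 3-exo-tet closure of the oxirane, forming C5–C6 and O–C6 in one operation. The closest known reaction type is the intermolecular Darzens condensation of α-chloro ketone enolates with ketones; running it within one chain to close a carbocycle is the new element. C5 is set by C7: lithium held between the C5 carbonyl oxygen and the dioxolane oxygen on C7 fixes the C5–C7 rotamer so that C6 enters anti to C8, and the 4S silyloxy group, which ends pseudo-equatorial and trans to the C7 branch, should reinforce this face. C6 is set by the displacement, which needs alkoxide and chloride anti, so only the cis-fused oxirane can form and a syn chloro aldolate returns by retro-aldol or by epimerisation at C6. The step needs enolisation at C6 and not at the thermodynamically more acidic C4–H or at C7–H; this is secured by the unhindered primary position against two tertiary α-oxygenated ones, by a bulky amide base at −78 °C, and by adding 14 to the base so that no free ketone is left to shuttle protons. It needs C6 within reach of C5, secured by the Z C2=C3 bond inherited from the butenolide, and a reactive acceptor, secured by the two α-oxygen substituents of the C5 ketone. High dilution should suppress intermolecular aldol and alkylation, and a single equivalent of base protects the γ-hydrogen at C4 of 16.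

Step 11
Reactants: 16 epoxy enone
Product: 17 C7,C8-diol
Conditions: AcOH/H2O/THF (3:1:1), 35 °C
Reagents that add atoms: none
Why: Acid-catalysed hydrolysis of a terminal isopropylidene acetal; the hindered secondary tert-butyldimethylsilyl ether, the primary triisopropylsilyl ether and the acyl-deactivated oxirane should tolerate aqueous acetic acid.

Step 12
Reactants: 17 C7,C8-diol; 18 2-(triphenylphosphoranylidene)propanal
Product: 20 (8E)-hydroxy enal, via hydroxy aldehyde 19 (not isolated)
Conditions: TEMPO (0.2 equiv), PhI(OAc)2 (1.1 equiv), CH2Cl2, 0 °C → rt; then 18 (2.5 equiv), 40 °C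
Reagents that add atoms: none
Why: Nitroxyl-catalysed oxidation selective for the primary hydroxyl of a 1,2-diol, followed in the same flask by Wittig olefination of the sensitive 2-hydroxy aldehyde 19 with the stabilised ylide 18, which should give the E trisubstituted enal. The near-neutral medium should leave C7 unepimerised.

Step 13
Reactants: 20 (8E)-hydroxy enal; 21 (triphenylphosphoranylidene)acetaldehyde
Product: 22 (8E,10E)-hydroxy dienal
Conditions: PhMe, 60 °C
Reagents that add atoms: none
Why: Wittig olefination with a formyl-stabilised ylide extends the enal by two carbons with E selectivity; the product is a vinylogous, less electrophilic aldehyde, so a second homologation should be slow with a small excess of 21.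

Step 14
Reactants: 22 (8E,10E)-hydroxy dienal
Product: 23 C7 acetate
Conditions: Ac2O, pyridine, DMAP (cat.), CH2Cl2, 0 °C
Reagents that add atoms: acetic anhydride, CC(=O)OC(C)=O
Why: DMAP-catalysed acylation of the secondary allylic alcohol; mild enough to leave the oxirane and the dienal alone.

Step 15
Reactants: 23 C7 acetate
Product: 24 diol with free C2 hydroxymethyl and C4 hydroxyl
Conditions: HF·pyridine, THF, 0 °C → rt
Reagents that add atoms: none
Why: Fluoride-mediated desilylation removes both silyl ethers under mildly acidic conditions that the acetate, the oxirane and the dienal should tolerate.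

Step 16
Reactants: 24 diol
Product: 25 primary acetate with free C4 hydroxyl
Conditions: AcCl (1.1 equiv), 2,4,6-collidine, CH2Cl2, −78 °C
Reagents that add atoms: acetyl chloride, CC(Cl)=O
Why: Selective acylation of a primary alcohol with acetyl chloride and a hindered pyridine base at low temperature; the secondary C4 hydroxyl next to the quaternary C5 should react much more slowly.

Step 17
Reactants: 25 primary acetate
Product: 26 target CNP0307549.1
Conditions: Dess–Martin periodinane, NaHCO3, CH2Cl2, 0 °C → rt
Reagents that add atoms: none
Why: Dess–Martin oxidation of the allylic C4 alcohol removes the sacrificial stereocentre; the buffered neutral conditions should spare the epoxy-enedione, both acetates and the dienal.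

## Compound list

1 | furan-2(5H)-one | O=C1OCC=C1 | starting material
2 | formaldehyde | C=O | starting material
3 | 3-(hydroxymethyl)furan-2(5H)-one | O=C1OCC=C1CO | intermediate
4 | 2-(triisopropylsilyloxy)-3-[(triisopropylsilyloxy)methyl]furan | CC(C)[Si](C(C)C)(C(C)C)OCc1ccoc1O[Si](C(C)C)(C(C)C)C(C)C | intermediate
5 | (S)-2,2-dimethyl-1,3-dioxolane-4-carbaldehyde ((S)-glyceraldehyde acetonide) | O=C[C@@H]1COC(C)(C)O1 | starting material
6 | (5S)-5-{(R)-[(4S)-2,2-dimethyl-1,3-dioxolan-4-yl](hydroxy)methyl}-3-[(triisopropylsilyloxy)methyl]furan-2(5H)-one | CC(C)[Si](C(C)C)(C(C)C)OCC1=C[C@@H]([C@@H](O)[C@@H]2COC(C)(C)O2)OC1=O | intermediate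
7 | (5S)-5-{(R)-[(4S)-2,2-dimethyl-1,3-dioxolan-4-yl](triethylsilyloxy)methyl}-3-[(triisopropylsilyloxy)methyl]furan-2(5H)-one | CC(C)[Si](C(C)C)(C(C)C)OCC1=C[C@@H]([C@@H](O[Si](CC)(CC)CC)[C@@H]2COC(C)(C)O2)OC1=O | intermediate
8 | (2Z,4S,5R)-5-[(4S)-2,2-dimethyl-1,3-dioxolan-4-yl]-4-hydroxy-N-methoxy-N-methyl-5-(triethylsilyloxy)-2-[(triisopropylsilyloxy)methyl]pent-2-enamide | CON(C)C(=O)/C(CO[Si](C(C)C)(C(C)C)C(C)C)=C\[C@H](O)[C@@H](O[Si](CC)(CC)CC)[C@@H]1COC(C)(C)O1 | intermediate
9 | (2Z,4S,5S)-4-(tert-butyldimethylsilyloxy)-5-[(4S)-2,2-dimethyl-1,3-dioxolan-4-yl]-N-methoxy-N-methyl-5-(triethylsilyloxy)-2-[(triisopropylsilyloxy)methyl]pent-2-enamide (descriptor at C5 changes by priority only) | CON(C)C(=O)/C(CO[Si](C(C)C)(C(C)C)C(C)C)=C\[C@H](O[Si](C)(C)C(C)(C)C)[C@@H](O[Si](CC)(CC)CC)[C@@H]1COC(C)(C)O1 | intermediate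
10 | chloroiodomethane | ClCI | starting material
11 | lithium alkoxide of the tetrahedral carbenoid adduct of 9 (chloromethyl, N-methoxy-N-methylamino and oxido groups on C1; not isolated) | [Li+].[O-]C(CCl)(N(C)OC)/C(CO[Si](C(C)C)(C(C)C)C(C)C)=C\[C@H](O[Si](C)(C)C(C)(C)C)[C@@H](O[Si](CC)(CC)CC)[C@@H]1COC(C)(C)O1 | intermediate
12 | (3Z,5S,6S)-5-(tert-butyldimethylsilyloxy)-1-chloro-6-[(4S)-2,2-dimethyl-1,3-dioxolan-4-yl]-6-(triethylsilyloxy)-3-[(triisopropylsilyloxy)methyl]hex-3-en-2-one | ClCC(=O)/C(CO[Si](C(C)C)(C(C)C)C(C)C)=C\[C@H](O[Si](C)(C)C(C)(C)C)[C@@H](O[Si](CC)(CC)CC)[C@@H]1COC(C)(C)O1 | intermediate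
13 | (3Z,5S,6S)-5-(tert-butyldimethylsilyloxy)-1-chloro-6-[(4S)-2,2-dimethyl-1,3-dioxolan-4-yl]-6-hydroxy-3-[(triisopropylsilyloxy)methyl]hex-3-en-2-one | ClCC(=O)/C(CO[Si](C(C)C)(C(C)C)C(C)C)=C\[C@H](O[Si](C)(C)C(C)(C)C)[C@@H](O)[C@@H]1COC(C)(C)O1 | intermediate
14 | (2S,3Z)-2-(tert-butyldimethylsilyloxy)-6-chloro-1-[(4S)-2,2-dimethyl-1,3-dioxolan-4-yl]-4-[(triisopropylsilyloxy)methyl]hex-3-ene-1,5-dione (4S,7S in target numbering) | ClCC(=O)/C(CO[Si](C(C)C)(C(C)C)C(C)C)=C\[C@H](O[Si](C)(C)C(C)(C)C)C(=O)[C@@H]1COC(C)(C)O1 | intermediate
15 | lithium 6-chloro-5-oxido aldolate: cyclohex-2-enone with C4 silyl ether, C5 oxido and dioxolanyl groups, C6 chlorine trans to the oxido group (not isolated) | CC(C)[Si](C(C)C)(C(C)C)OCC1=C[C@H](O[Si](C)(C)C(C)(C)C)[C@@]([O-])([C@@H]2COC(C)(C)O2)[C@@H](Cl)C1=O.[Li+] | intermediate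
16 | (4S,5R,6S)-4-(tert-butyldimethylsilyloxy)-5-[(4S)-2,2-dimethyl-1,3-dioxolan-4-yl]-5,6-epoxy-2-[(triisopropylsilyloxy)methyl]cyclohex-2-en-1-one | CC(C)[Si](C(C)C)(C(C)C)OCC1=C[C@H](O[Si](C)(C)C(C)(C)C)[C@]2([C@@H]3COC(C)(C)O3)O[C@@H]2C1=O | intermediate
17 | (4S,5R,6S)-4-(tert-butyldimethylsilyloxy)-5-[(1S)-1,2-dihydroxyethyl]-5,6-epoxy-2-[(triisopropylsilyloxy)methyl]cyclohex-2-en-1-one | CC(C)[Si](C(C)C)(C(C)C)OCC1=C[C@H](O[Si](C)(C)C(C)(C)C)[C@]2([C@@H](O)CO)O[C@@H]2C1=O | intermediate
18 | 2-(triphenylphosphoranylidene)propanal | CC(C=O)=P(c1ccccc1)(c1ccccc1)c1ccccc1 | starting material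
19 | C8 aldehyde of 17: 2-hydroxy-2-(ring C5)acetaldehyde, C7 spatially unchanged (not isolated) | CC(C)[Si](C(C)C)(C(C)C)OCC1=C[C@H](O[Si](C)(C)C(C)(C)C)[C@]2([C@@H](O)C=O)O[C@@H]2C1=O | intermediate
20 | (4S,5R,6S)-4-(tert-butyldimethylsilyloxy)-5,6-epoxy-5-[(1S,2E)-1-hydroxy-3-methyl-4-oxobut-2-en-1-yl]-2-[(triisopropylsilyloxy)methyl]cyclohex-2-en-1-one | CC(C)[Si](C(C)C)(C(C)C)OCC1=C[C@H](O[Si](C)(C)C(C)(C)C)[C@]2([C@@H](O)/C=C(C)/C=O)O[C@@H]2C1=O | intermediate
21 | (triphenylphosphoranylidene)acetaldehyde | O=CC=P(c1ccccc1)(c1ccccc1)c1ccccc1 | starting material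
22 | (4S,5R,6S)-4-(tert-butyldimethylsilyloxy)-5,6-epoxy-5-[(1S,2E,4E)-1-hydroxy-3-methyl-6-oxohexa-2,4-dien-1-yl]-2-[(triisopropylsilyloxy)methyl]cyclohex-2-en-1-one | CC(C)[Si](C(C)C)(C(C)C)OCC1=C[C@H](O[Si](C)(C)C(C)(C)C)[C@]2([C@@H](O)/C=C(C)/C=C/C=O)O[C@@H]2C1=O | intermediate
23 | (4S,5R,6S)-5-[(1S,2E,4E)-1-acetoxy-3-methyl-6-oxohexa-2,4-dien-1-yl]-4-(tert-butyldimethylsilyloxy)-5,6-epoxy-2-[(triisopropylsilyloxy)methyl]cyclohex-2-en-1-one | CC(C)[Si](C(C)C)(C(C)C)OCC1=C[C@H](O[Si](C)(C)C(C)(C)C)[C@]2([C@H](/C=C(C)/C=C/C=O)OC(C)=O)O[C@@H]2C1=O | intermediate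
24 | (4S,5R,6S)-5-[(1S,2E,4E)-1-acetoxy-3-methyl-6-oxohexa-2,4-dien-1-yl]-5,6-epoxy-4-hydroxy-2-(hydroxymethyl)cyclohex-2-en-1-one | OCC1=C[C@H](O)[C@]2([C@H](/C=C(C)/C=C/C=O)OC(C)=O)O[C@@H]2C1=O | intermediate
25 | (4S,5R,6S)-2-(acetoxymethyl)-5-[(1S,2E,4E)-1-acetoxy-3-methyl-6-oxohexa-2,4-dien-1-yl]-5,6-epoxy-4-hydroxycyclohex-2-en-1-one | CC(=O)OCC1=C[C@H](O)[C@]2([C@H](/C=C(C)/C=C/C=O)OC(C)=O)O[C@@H]2C1=O | intermediate
26 | (5R,6S)-2-(acetoxymethyl)-5-[(1S,2E,4E)-1-acetoxy-3-methyl-6-oxohexa-2,4-dien-1-yl]-5,6-epoxycyclohex-2-ene-1,4-dione (CNP0307549.1) | CC(=O)OCC1=CC(=O)[C@]2([C@H](/C=C(C)/C=C/C=O)OC(C)=O)O[C@@H]2C1=O | target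

## Step count and least certain steps

Total: 17 steps. Longest linear sequence: 17 steps, from 1 to 26; 2, 5, 10, 18 and 21 enter as purchased building blocks.

**Step 10 (key step, proposed new method).** The most likely failure is proton transfer from the more acidic C4–H to the C6 enolate before ring closure, which leads to alkene isomerisation or to alkylation at C4. Second to it is erosion of face selection at C5 if lithium does not hold the dioxolane oxygen. The fallback sets out from 14 and returns at 16, and it separates the two bond formations with known reactions. 14 would be deprotonated with LiN(SiMe3)2 at −100 °C with Me3SiCl already present, so that the C6 enolate is trapped as it forms, giving the C6 trimethylsilyl enol ether F1. MgBr2·OEt2 in CH2Cl2 would then promote a chelation-controlled intramolecular Mukaiyama aldol addition with no base present, giving the 6-chloro-5-hydroxy ketone F2. K2CO3 in MeCN would close F2 to 16; a C6 epimer of F2 equilibrates through the α-chloro ketone enol before closure.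

**Step 12.** The iodane may cleave the 1,2-diol, or the free 2-hydroxy aldehyde may dimerise or rearrange before the sluggish formyl ylide reacts. The fallback sets out from 17 and returns at 23. The primary hydroxyl would be silylated selectively (Et3SiCl, 2,6-lutidine, −78 °C) to the C8 triethylsilyl ether F3 and the C7 hydroxyl acetylated to F4. Swern conditions, which oxidise primary triethylsilyl ethers directly, would give the 2-acetoxy aldehyde F5 without a free alcohol that could take up the acetyl group. Wittig reaction with 18 would give the acetoxy enal F6, and a second Wittig reaction with 21 would give 23.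

**Step 5.** The aluminium amide may add in conjugate fashion or act as a base (γ-deprotonation with loss of the C5 silyloxy group), and the hydroxy amide may relactonise. The fallback sets out from 7 and returns at 9. Saponification with LiOH in THF/H2O at 0 °C would give the lithium (Z)-4-hydroxy carboxylate F7, which cannot lactonise as its salt. Silylation with t-BuMe2SiCl and imidazole would give the silyl ester silyl ether F8, and K2CO3 in aqueous MeOH would cleave only the silyl ester to the acid F9. Carbodiimide coupling with N,O-dimethylhydroxylamine would give 9.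

**Step 7.** The carbenoid may decompose by α-elimination before it adds to the hindered, α-branched Z-enamide. The fallback sets out from 9 and returns at 12. MeLi would give the methyl enone F10. Kinetic deprotonation with LiN(SiMe3)2 and Me3SiCl would give the cross-conjugated silyl dienol ether F11, the methyl group being the only α-position of this ketone. N-Chlorosuccinimide would chlorinate F11 at the terminal carbon to 12.

**Step 1.** The butenolide may be consumed by dimerisation through its dienolate faster than the phosphine adduct is intercepted by formaldehyde. The fallback sets out from 1 and returns at 3, using a sulfide as a stoichiometric stand-in for the catalyst. Conjugate addition of thiophenol (Et3N cat.) would give the sulfide F12. Its lithium enolate (LiN(i-Pr)2, −78 °C) would be hydroxymethylated with monomeric formaldehyde to F13. Oxidation with m-chloroperbenzoic acid would give the sulfoxide F14, whose thermal syn-elimination towards the acidic α-hydrogen restores the conjugated ring alkene of 3.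

## Further compounds

F1 | step 10 | C6 trimethylsilyl enol ether of 14 (enol geometry not fixed) | ClC=C(O[Si](C)(C)C)/C(CO[Si](C(C)C)(C(C)C)C(C)C)=C\[C@H](O[Si](C)(C)C(C)(C)C)C(=O)[C@@H]1COC(C)(C)O1
F2 | step 10 | 6-chloro-5-hydroxy ketone (neutral chlorohydrin corresponding to 15) | CC(C)[Si](C(C)C)(C(C)C)OCC1=C[C@H](O[Si](C)(C)C(C)(C)C)[C@@](O)([C@@H]2COC(C)(C)O2)[C@@H](Cl)C1=O
F3 | step 12 | C8 triethylsilyl ether of 17 | CC(C)[Si](C(C)C)(C(C)C)OCC1=C[C@H](O[Si](C)(C)C(C)(C)C)[C@]2([C@@H](O)CO[Si](CC)(CC)CC)O[C@@H]2C1=O
F4 | step 12 | C7 acetate of F3 | CC(C)[Si](C(C)C)(C(C)C)OCC1=C[C@H](O[Si](C)(C)C(C)(C)C)[C@]2([C@H](CO[Si](CC)(CC)CC)OC(C)=O)O[C@@H]2C1=O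
F5 | step 12 | 2-acetoxy aldehyde (C8 aldehyde, C7 acetate) | CC(C)[Si](C(C)C)(C(C)C)OCC1=C[C@H](O[Si](C)(C)C(C)(C)C)[C@]2([C@H](C=O)OC(C)=O)O[C@@H]2C1=O
F6 | step 12 | (8E)-acetoxy enal | CC(C)[Si](C(C)C)(C(C)C)OCC1=C[C@H](O[Si](C)(C)C(C)(C)C)[C@]2([C@H](/C=C(C)/C=O)OC(C)=O)O[C@@H]2C1=O
F7 | step 5 | lithium (Z)-4-hydroxy carboxylate from 7 | [Li+].[O-]C(=O)/C(CO[Si](C(C)C)(C(C)C)C(C)C)=C\[C@H](O)[C@@H](O[Si](CC)(CC)CC)[C@@H]1COC(C)(C)O1
F8 | step 5 | tert-butyldimethylsilyl ester, C4 tert-butyldimethylsilyl ether | CC(C)(C)[Si](C)(C)OC(=O)/C(CO[Si](C(C)C)(C(C)C)C(C)C)=C\[C@H](O[Si](C)(C)C(C)(C)C)[C@@H](O[Si](CC)(CC)CC)[C@@H]1COC(C)(C)O1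
F9 | step 5 | (Z)-4-(tert-butyldimethylsilyloxy) carboxylic acid | OC(=O)/C(CO[Si](C(C)C)(C(C)C)C(C)C)=C\[C@H](O[Si](C)(C)C(C)(C)C)[C@@H](O[Si](CC)(CC)CC)[C@@H]1COC(C)(C)O1
F10 | step 7 | (Z)-methyl enone from 9 | CC(=O)/C(CO[Si](C(C)C)(C(C)C)C(C)C)=C\[C@H](O[Si](C)(C)C(C)(C)C)[C@@H](O[Si](CC)(CC)CC)[C@@H]1COC(C)(C)O1
F11 | step 7 | trimethylsilyl dienol ether of F10 | C=C(O[Si](C)(C)C)/C(CO[Si](C(C)C)(C(C)C)C(C)C)=C\[C@H](O[Si](C)(C)C(C)(C)C)[C@@H](O[Si](CC)(CC)CC)[C@@H]1COC(C)(C)O1
F12 | step 1 | 4-(phenylsulfanyl)oxolan-2-one (racemic) | O=C1CC(Sc2ccccc2)CO1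
F13 | step 1 | 3-(hydroxymethyl)-4-(phenylsulfanyl)oxolan-2-one (racemic, both centres lost on elimination) | O=C1OCC(Sc2ccccc2)C1CO
F14 | step 1 | 3-(hydroxymethyl)-4-(phenylsulfinyl)oxolan-2-one (racemic) | O=C1OCC(S(=O)c2ccccc2)C1CO
A1 | alternative 1 | benzoic acid | OC(=O)c1ccccc1
A2 | alternative 1 | (1S,2R)-1,2-dihydroxycyclohexa-3,5-diene-1-carboxylic acid | C1=C[C@@H](O)[C@](O)(C(O)=O)C=C1
A3 | alternative 2 | open-chain epoxy diene diol with C3 vinyl and 1,1-disubstituted C2 alkene, both acetates and C12 dioxolane | C=C[C@@H](O)[C@]1([C@H](/C=C(C)/C=C/C2OCCO2)OC(C)=O)O[C@@H]1[C@H](O)C(=C)COC(C)=O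
A4 | alternative 2 | epoxycyclohexene-1,4-diol with both acetates and C12 dioxolane | CC(=O)OCC1=C[C@@H](O)[C@]2([C@H](/C=C(C)/C=C/C3OCCO3)OC(C)=O)O[C@@H]2[C@@H]1O
A5 | alternative 3 | pentacarbonyl{methoxy[3-(tert-butyldimethylsilyloxy)prop-1-en-2-yl]carbene}chromium | COC(C(=C)CO[Si](C)(C)C(C)(C)C)=[Cr](=C=O)(=C=O)(=C=O)(=C=O)=C=O
A6 | alternative 3 | terminal propargylic alkyne with C7 silyl ether and C12 dimethyl acetal | C#C[C@H](/C=C(C)/C=C/C(OC)OC)O[Si](C)(C)C(C)(C)C
A7 | alternative 3 | 2,5-disubstituted 4-methoxyphenol carrying C7 | COc1cc([C@H](/C=C(C)/C=C/C(OC)OC)O[Si](C)(C)C(C)(C)C)c(O)cc1CO[Si](C)(C)C(C)(C)C
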